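**Strategy.** Furan B carries the furan-A-methyl group at B2 and the side chain at B4, with hydrogen at B3 and B5. That pattern is disconnected to a butenolide (B5 as lactone carbonyl, B2 as a racemic carbinol carbon) whose B3=B4 bond is made by ring-closing metathesis. One operation closes ring B and fixes the 2,4-pattern from the choice of alcohol and acid; reduction and dehydration then aromatise it. The precursor is the ester of racemic 1-(furan-3-yl)but-3-en-2-ol with 5-silyloxy-2-methylidenepentanoic acid. The chain is then grown by Wittig, Takai and Negishi steps with a Roche-ester zinc reagent, and the tetronic acid is attached by aldol condensation.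

Key step: step 7

Remark 1: ring A is the 3-substituted furan, ring B the 2,4-disubstituted furan (O1, B2 to B5), ring C the tetronic acid.
Remark 2: the target centre is (S); it is taken from methyl (S)-3-hydroxy-2-methylpropanoate, because here the ester carbon becomes the ylidene CH and the CH2OH carbon becomes the allylic CH2, so the priority order at the centre is the same in both compounds.
Remark 3: compounds 6 and 24 are treated as catalogue materials.

**Step 1**
Reactants: 1 2-(furan-3-yl)acetic acid
Product: 2 2-(furan-3-yl)ethan-1-ol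
Conditions: LiAlH4, THF, 0 °C → rt; aq. NaOH work-up
Reagents that add atoms: none
Why: Hydride reduction of a carboxylic acid to the primary alcohol, with the aromatic furan inert to LiAlH4 and no stereocentre formed.

**Step 2**
Reactants: 2 2-(furan-3-yl)ethan-1-ol
Product: 4 (±)-1-(furan-3-yl)but-3-en-2-ol, via 2-(furan-3-yl)acetaldehyde 3 (not isolated)
Conditions: (COCl)2, DMSO, THF, −78 → −35 °C; Et3N; then CH2=CHMgBr (excess), −78 → 0 °C; aq. NH4Cl
Reagents that add atoms: vinylmagnesium bromide, C=C[Mg]Br
Why: Swern oxidation gives the self-condensing arylacetaldehyde, which is trapped in the same flask by Grignard 1,2-addition so that it is never handled; the carbinol centre is made racemic on purpose because step 8 erases it.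

**Step 3**
Reactants: 5 diethyl malonate; 6 (3-bromopropoxy)(tert-butyl)dimethylsilane
Product: 7 diethyl 2-{3-[(tert-butyldimethylsilyl)oxy]propyl}propanedioate
Conditions: NaH, THF/DMF, 0 °C; 6, NaI (cat.), 60 °C; excess 5
Reagents that add atoms: none
Why: Malonic ester alkylation, an SN2 displacement of a primary bromide by the sodium enolate, with excess malonate holding back dialkylation and the silyl ether inert.

**Step 4**
Reactants: 7 diethyl 2-{3-[(tert-butyldimethylsilyl)oxy]propyl}propanedioate
Product: 8 2-{3-[(tert-butyldimethylsilyl)oxy]propyl}propanedioic acid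
Conditions: KOH, EtOH/H2O, rt; then cold aq. KHSO4
Reagents that add atoms: potassium hydroxide, [K+].[OH-]
Why: Saponification of both ethyl esters by hydroxide; a primary silyl ether of this type withstands aqueous-alcoholic base and a brief cold acidification.

**Step 5**
Reactants: 8 2-{3-[(tert-butyldimethylsilyl)oxy]propyl}propanedioic acid
Product: 9 5-[(tert-butyldimethylsilyl)oxy]-2-methylidenepentanoic acid
Conditions: (CH2O)n, Et2NH, EtOAc, reflux; then cold aq. KHSO4
Reagents that add atoms: paraformaldehyde (formaldehyde), C=O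
Why: Mannich-type decarboxylative methylenation of a monosubstituted malonic acid, in which the malonate carbon adds to the iminium ion and loss of CO2 with expulsion of the amine gives the 2-substituted acrylic acid directly as the free acid.

**Step 6**
Reactants: 4 (±)-1-(furan-3-yl)but-3-en-2-ol; 9 5-[(tert-butyldimethylsilyl)oxy]-2-methylidenepentanoic acid
Product: 10 (±)-1-(furan-3-yl)but-3-en-2-yl 5-[(tert-butyldimethylsilyl)oxy]-2-methylidenepentanoate
Conditions: DCC, DMAP (cat.), CH2Cl2, 0 °C → rt
Reagents that add atoms: none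
Why: Steglich esterification (carbodiimide activation, acyl transfer by DMAP) joins the secondary allylic alcohol to the acrylic acid under neutral conditions that spare furan A, the silyl ether and both alkenes.

**Step 7**
Reactants: 10 (±)-1-(furan-3-yl)but-3-en-2-yl 5-[(tert-butyldimethylsilyl)oxy]-2-methylidenepentanoate
Product: 11 (±)-3-{3-[(tert-butyldimethylsilyl)oxy]propyl}-5-(furan-3-ylmethyl)furan-2(5H)-one
Conditions: second-generation Grubbs catalyst RuCl2(H2IMes)(PCy3)(=CHPh) (5 mol %), 1,4-benzoquinone (10 mol %), toluene (0.01 M), 80 °C, Ar sparge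
Reagents that add atoms: none
Why: The ruthenium benzylidene first exchanges with the monosubstituted vinyl group of the allylic ester, and the new alkylidene adds intramolecularly to the 1,1-disubstituted acrylate alkene by [2+2] cycloaddition; cycloreversion of the ruthenacyclobutane releases the butenolide, and the chain-carrying methylidene loses ethene. The closest known reaction type is the ring-closing metathesis of allylic esters of 2-substituted acrylic acids to α-substituted butenolides with N-heterocyclic-carbene ruthenium catalysts. The one ring formed is the five-membered lactone, closed by making the endocyclic C3=C4 double bond (B3=B4 of the later furan) between the two alkene carbons that give up their CH2 groups. No stereocentre is created, and the racemic carbinol carbon is a spectator that step 8 removes. The step needs ring closure over intermolecular metathesis and reaction at the two terminal alkenes only: dilution, heat and removal of ethene favour the five-membered ring, aromatic furan A and the silyl ether do not engage the carbene, and benzoquinone suppresses ruthenium-hydride alkene migration.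

**Step 8**
Reactants: 11 (±)-3-{3-[(tert-butyldimethylsilyl)oxy]propyl}-5-(furan-3-ylmethyl)furan-2(5H)-one
Product: 13 tert-butyl{3-[5-(furan-3-ylmethyl)furan-3-yl]propoxy}dimethylsilane, via lactol 12 (not isolated)
Conditions: i-Bu2AlH, CH2Cl2, −78 °C; then 0.5 M aq. HCl, 0 °C, short contact
Reagents that add atoms: none
Why: Partial reduction of the lactone stops at the lactol aluminate at −78 °C, and acid ionises the allylic hemiacetal to an oxocarbenium ion that loses the B2 proton, so dehydration–aromatisation gives furan B and deletes the sacrificial stereocentre while the brief cold acid leaves the silyl ether intact.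

**Step 9**
Reactants: 13 tert-butyl{3-[5-(furan-3-ylmethyl)furan-3-yl]propoxy}dimethylsilane
Product: 14 3-[5-(furan-3-ylmethyl)furan-3-yl]propan-1-ol
Conditions: n-Bu4NF, THF, 0 °C → rt
Reagents that add atoms: none
Why: Fluoride-driven desilylation under non-acidic conditions that are safe for the bis-furylmethane.

**Step 10**
Reactants: 14 3-[5-(furan-3-ylmethyl)furan-3-yl]propan-1-ol
Product: 15 3-[5-(furan-3-ylmethyl)furan-3-yl]propanal
Conditions: Dess–Martin periodinane, pyridine, CH2Cl2, 0 °C → rt
Reagents that add atoms: none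
Why: Dess–Martin oxidation stops cleanly at the aldehyde, and pyridine buffers the acetic acid so that the acid-sensitive furans are not exposed.

**Step 11**
Reactants: 15 3-[5-(furan-3-ylmethyl)furan-3-yl]propanal
Product: 16 (2E)-5-[5-(furan-3-ylmethyl)furan-3-yl]-2-methylpent-2-enal
Conditions: Ph3P=C(CH3)CHO, toluene, 90 °C
Reagents that add atoms: 2-(triphenylphosphoranylidene)propanal, CC(C=O)=P(c1ccccc1)(c1ccccc1)c1ccccc1
Why: Wittig olefination with a formyl-stabilised ylide is thermodynamically controlled and gives the (E)-2-methyl enal, and the ylide attacks the saturated aldehyde far faster than the conjugated product.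

**Step 12**
Reactants: 16 (2E)-5-[5-(furan-3-ylmethyl)furan-3-yl]-2-methylpent-2-enal
Product: 17 2-(furan-3-ylmethyl)-4-[(3E,5E)-6-iodo-4-methylhexa-3,5-dien-1-yl]furan
Conditions: CrCl2, CHI3, THF/1,4-dioxane, 0 °C → rt, dark
Reagents that add atoms: iodoform, IC(I)I
Why: Takai olefination, in which the geminal dichromium species from CHI3 adds to the aldehyde and eliminates to the (E)-vinyl iodide, with the existing trisubstituted alkene and the furans untouched.

**Step 13**
Reactants: 18 methyl (2S)-3-hydroxy-2-methylpropanoate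
Product: 19 methyl (2R)-3-iodo-2-methylpropanoate
Conditions: I2, PPh3, imidazole, CH2Cl2, 0 °C → rt
Reagents that add atoms: iodine, II
Why: Appel-type iodination displaces the activated primary oxygen by SN2 at CH2, so the neighbouring stereocentre is not touched and its descriptor changes to R only because CH2I outranks the ester.

**Step 14**
Reactants: 19 methyl (2R)-3-iodo-2-methylpropanoate; 17 2-(furan-3-ylmethyl)-4-[(3E,5E)-6-iodo-4-methylhexa-3,5-dien-1-yl]furan
Product: 21 methyl (2S,4E,6E)-9-[5-(furan-3-ylmethyl)furan-3-yl]-2,6-dimethylnona-4,6-dienoate, via alkylzinc iodide 20 (not isolated)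
Conditions: Zn dust (activated with BrCH2CH2Br, Me3SiCl), DMF, rt; then 17, PdCl2(dppf) (5 mol %), THF/DMF, rt → 40 °C, dark
Reagents that add atoms: none
Why: Zinc insertion gives the configurationally stable β-zincio ester, and Negishi coupling (oxidative addition, transmetalation, reductive elimination) joins C(sp3) to C(sp2) with retention of the (E,E)-diene geometry, the wide-bite dppf ligand favouring reductive elimination over β-hydride loss.

**Step 15**
Reactants: 21 methyl (2S,4E,6E)-9-[5-(furan-3-ylmethyl)furan-3-yl]-2,6-dimethylnona-4,6-dienoate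
Product: 22 (2S,4E,6E)-9-[5-(furan-3-ylmethyl)furan-3-yl]-2,6-dimethylnona-4,6-dien-1-ol
Conditions: LiAlH4, THF, 0 °C; aq. NaOH work-up
Reagents that add atoms: none
Why: Hydride reduction of the ester to the primary alcohol proceeds without enolisation, so the (S) centre is kept, and the diene and furans are inert.

**Step 16**
Reactants: 22 (2S,4E,6E)-9-[5-(furan-3-ylmethyl)furan-3-yl]-2,6-dimethylnona-4,6-dien-1-ol
Product: 23 (2S,4E,6E)-9-[5-(furan-3-ylmethyl)furan-3-yl]-2,6-dimethylnona-4,6-dienal
Conditions: Dess–Martin periodinane, pyridine, CH2Cl2, 0 °C; used at once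
Reagents that add atoms: none
Why: Dess–Martin oxidation gives the α-branched aldehyde under near-neutral conditions that preserve α-stereocentres.

**Step 17**
Reactants: 24 4-hydroxy-3-methylfuran-2(5H)-one
Product: 25 4-methoxy-3-methylfuran-2(5H)-one
Conditions: (CH3O)2SO2, K2CO3, acetone, reflux
Reagents that add atoms: dimethyl sulfate, COS(=O)(=O)OC
Why: O-alkylation of the vinylogous acid by a hard methylating agent masks the acidic hydroxyl so that C5 can be lithiated.

**Step 18**
Reactants: 25 4-methoxy-3-methylfuran-2(5H)-one; 23 (2S,4E,6E)-9-[5-(furan-3-ylmethyl)furan-3-yl]-2,6-dimethylnona-4,6-dienal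
Product: 28 (5Z)-5-{(2S,4E,6E)-9-[5-(furan-3-ylmethyl)furan-3-yl]-2,6-dimethylnona-4,6-dien-1-ylidene}-4-methoxy-3-methylfuran-2(5H)-one, via aldol adduct 26 (not isolated), via mesylate 27 (not isolated)
Conditions: LiN(i-Pr)2, THF, −78 °C; 23; then CH3SO2Cl, −78 → 0 °C; then DBU, 0 °C → rt
Reagents that add atoms: none
Why: C5 lithiation of the methyl tetronate and aldol addition, then mesylation and E1cB elimination, should give the thermodynamically preferred (Z)-ylidene with the chain syn to the ring oxygen and away from the 4-methoxy group; the two transient carbinol centres are destroyed and the allylic (S) centre is too weakly acidic for DBU.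

**Step 19**
Reactants: 28 (5Z)-5-{(2S,4E,6E)-9-[5-(furan-3-ylmethyl)furan-3-yl]-2,6-dimethylnona-4,6-dien-1-ylidene}-4-methoxy-3-methylfuran-2(5H)-one
Product: 29 (5Z)-5-{(2S,4E,6E)-9-[5-(furan-3-ylmethyl)furan-3-yl]-2,6-dimethylnona-4,6-dien-1-ylidene}-4-hydroxy-3-methylfuran-2(5H)-one
Conditions: LiCl, DMSO, 60 °C; then cold dilute aq. HCl (pH 3)
Reagents that add atoms: none
Why: SN2 demethylation of the vinylogous ester by chloride in a dipolar aprotic solvent expels the stabilised tetronate, and these neutral conditions leave the diene, both furans, the (Z)-alkene and the stereocentre unchanged.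

**Compound list**
1 | 2-(furan-3-yl)acetic acid | OC(=O)Cc1ccoc1 | starting material
2 | 2-(furan-3-yl)ethan-1-ol | OCCc1ccoc1 | intermediate
3 | 2-(furan-3-yl)acetaldehyde | O=CCc1ccoc1 | intermediate
4 | (±)-1-(furan-3-yl)but-3-en-2-ol | C=CC(O)Cc1ccoc1 | intermediate
5 | diethyl malonate | CCOC(=O)CC(=O)OCC | starting material
6 | (3-bromopropoxy)(tert-butyl)dimethylsilane | BrCCCO[Si](C)(C)C(C)(C)C | starting material
7 | diethyl 2-{3-[(tert-butyldimethylsilyl)oxy]propyl}propanedioate | CCOC(=O)C(CCCO[Si](C)(C)C(C)(C)C)C(=O)OCC | intermediate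
8 | 2-{3-[(tert-butyldimethylsilyl)oxy]propyl}propanedioic acid | OC(=O)C(CCCO[Si](C)(C)C(C)(C)C)C(=O)O | intermediate
9 | 5-[(tert-butyldimethylsilyl)oxy]-2-methylidenepentanoic acid | C=C(CCCO[Si](C)(C)C(C)(C)C)C(=O)O | intermediate
10 | (±)-1-(furan-3-yl)but-3-en-2-yl 5-[(tert-butyldimethylsilyl)oxy]-2-methylidenepentanoate | C=CC(Cc1ccoc1)OC(=O)C(=C)CCCO[Si](C)(C)C(C)(C)C | intermediate
11 | (±)-3-{3-[(tert-butyldimethylsilyl)oxy]propyl}-5-(furan-3-ylmethyl)furan-2(5H)-one | O=C1OC(Cc2ccoc2)C=C1CCCO[Si](C)(C)C(C)(C)C | intermediate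
12 | 3-{3-[(tert-butyldimethylsilyl)oxy]propyl}-5-(furan-3-ylmethyl)-2,5-dihydrofuran-2-ol (lactol, diastereomer mixture) | OC1OC(Cc2ccoc2)C=C1CCCO[Si](C)(C)C(C)(C)C | intermediate
13 | tert-butyl{3-[5-(furan-3-ylmethyl)furan-3-yl]propoxy}dimethylsilane | CC(C)(C)[Si](C)(C)OCCCc1coc(Cc2ccoc2)c1 | intermediate
14 | 3-[5-(furan-3-ylmethyl)furan-3-yl]propan-1-ol | OCCCc1coc(Cc2ccoc2)c1 | intermediate
15 | 3-[5-(furan-3-ylmethyl)furan-3-yl]propanal | O=CCCc1coc(Cc2ccoc2)c1 | intermediate
16 | (2E)-5-[5-(furan-3-ylmethyl)furan-3-yl]-2-methylpent-2-enal | O=C/C(C)=C/CCc1coc(Cc2ccoc2)c1 | intermediate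
17 | 2-(furan-3-ylmethyl)-4-[(3E,5E)-6-iodo-4-methylhexa-3,5-dien-1-yl]furan | I/C=C/C(C)=C/CCc1coc(Cc2ccoc2)c1 | intermediate
18 | methyl (2S)-3-hydroxy-2-methylpropanoate | COC(=O)[C@@H](C)CO | starting material
19 | methyl (2R)-3-iodo-2-methylpropanoate | COC(=O)[C@@H](C)CI | intermediate
20 | [(2R)-3-methoxy-2-methyl-3-oxopropyl]zinc iodide | COC(=O)[C@@H](C)C[Zn]I | intermediate
21 | methyl (2S,4E,6E)-9-[5-(furan-3-ylmethyl)furan-3-yl]-2,6-dimethylnona-4,6-dienoate | COC(=O)[C@@H](C)C/C=C/C(C)=C/CCc1coc(Cc2ccoc2)c1 | intermediate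
22 | (2S,4E,6E)-9-[5-(furan-3-ylmethyl)furan-3-yl]-2,6-dimethylnona-4,6-dien-1-ol | OC[C@@H](C)C/C=C/C(C)=C/CCc1coc(Cc2ccoc2)c1 | intermediate
23 | (2S,4E,6E)-9-[5-(furan-3-ylmethyl)furan-3-yl]-2,6-dimethylnona-4,6-dienal | O=C[C@@H](C)C/C=C/C(C)=C/CCc1coc(Cc2ccoc2)c1 | intermediate
24 | 4-hydroxy-3-methylfuran-2(5H)-one (3-methyltetronic acid) | CC1=C(O)COC1=O | starting material
25 | 4-methoxy-3-methylfuran-2(5H)-one | COC1=C(C)C(=O)OC1 | intermediate
26 | 5-{(2S,4E,6E)-9-[5-(furan-3-ylmethyl)furan-3-yl]-1-hydroxy-2,6-dimethylnona-4,6-dien-1-yl}-4-methoxy-3-methylfuran-2(5H)-one (mixture at the ring and carbinol centres) | COC1=C(C)C(=O)OC1C(O)[C@@H](C)C/C=C/C(C)=C/CCc1coc(Cc2ccoc2)c1 | intermediate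
27 | methanesulfonate of 26 | COC1=C(C)C(=O)OC1C(OS(C)(=O)=O)[C@@H](C)C/C=C/C(C)=C/CCc1coc(Cc2ccoc2)c1 | intermediate
28 | (5Z)-5-{(2S,4E,6E)-9-[5-(furan-3-ylmethyl)furan-3-yl]-2,6-dimethylnona-4,6-dien-1-ylidene}-4-methoxy-3-methylfuran-2(5H)-one | CC1=C(OC)/C(=C/[C@@H](C)C/C=C/C(C)=C/CCc2coc(Cc3ccoc3)c2)OC1=O | intermediate
29 | (5Z)-5-{(2S,4E,6E)-9-[5-(furan-3-ylmethyl)furan-3-yl]-2,6-dimethylnona-4,6-dien-1-ylidene}-4-hydroxy-3-methylfuran-2(5H)-one | CC1=C(O)/C(=C/[C@@H](C)C/C=C/C(C)=C/CCc2coc(Cc3ccoc3)c2)OC1=O | target

**Step count**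
Total steps: 19.
Longest linear sequence: 15 steps (3, 4, 5, 6, 7, 8, 9, 10, 11, 12, 14, 15, 16, 18, 19), counted from diethyl malonate 5.

**Steps most likely to fail**

Step 7. The electron-poor 1,1-disubstituted acrylate alkene may engage the carbene slowly, so intermolecular metathesis of the vinyl groups or ruthenium-hydride alkene migration could outrun ring closure. The fallback avoids metathesis and sets out from 2. The aldehyde 3 is made as in step 2 and trapped with the lithium acetylide of commercial tert-butyldimethyl(pent-4-yn-1-yloxy)silane (n-BuLi, THF, −78 °C) to give 1-(furan-3-yl)-7-[(tert-butyldimethylsilyl)oxy]hept-3-yn-2-ol F1. Hydroxyl-directed trans-hydroalumination with NaAlH2(OCH2CH2OCH3)2 followed by I2 at −78 °C should give (3Z)-1-(furan-3-yl)-4-iodo-7-[(tert-butyldimethylsilyl)oxy]hept-3-en-2-ol F2. Carbonylative lactonisation (PdCl2(PPh3)2, CO, K2CO3, THF), in which the cis hydroxyl captures the acyl-palladium species, comes back to the route at 11.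

Step 12. E-selectivity may be incomplete in the chromium-mediated olefination of a conjugated aldehyde, and the iododiene may isomerise or decompose in light. The fallback sets out from 16. Colvin homologation with lithiated trimethylsilyldiazomethane (Me3SiCHN2, LiN(i-Pr)2, THF, −78 → 0 °C) gives 2-(furan-3-ylmethyl)-4-[(3E)-4-methylhex-3-en-5-yn-1-yl]furan F3. Syn hydrozirconation with Cp2Zr(H)Cl (THF, rt) places zirconium on the terminal carbon and gives chlorobis(cyclopentadienyl)[(1E,3E)-6-[5-(furan-3-ylmethyl)furan-3-yl]-3-methylhexa-1,3-dien-1-yl]zirconium F4. Iodinolysis with retention (I2, 0 °C) comes back at 17 with the E geometry fixed by the mechanism.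

Step 18. The basic lithium dienolate may deprotonate the α-branched aldehyde instead of adding to it, which loses material and erodes the (S) centre, or the aldolate may revert before it is trapped. The fallback sets out from 25. Silylation (LiN(i-Pr)2, Me3SiCl, THF, −78 °C) gives [(4-methoxy-3-methylfuran-2-yl)oxy]trimethylsilane F5. A vinylogous Mukaiyama aldol addition of F5 to 23 (BF3·OEt2, CH2Cl2, −78 °C) forms the C5–C bond without a strong base and comes back at 26, which is mesylated and eliminated with DBU as in step 18.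

**Further compounds**
F1 | step 7 | 1-(furan-3-yl)-7-[(tert-butyldimethylsilyl)oxy]hept-3-yn-2-ol | OC(Cc1ccoc1)C#CCCCO[Si](C)(C)C(C)(C)C
F2 | step 7 | (3Z)-1-(furan-3-yl)-4-iodo-7-[(tert-butyldimethylsilyl)oxy]hept-3-en-2-ol | OC(Cc1ccoc1)/C=C(I)/CCCO[Si](C)(C)C(C)(C)C
F3 | step 12 | 2-(furan-3-ylmethyl)-4-[(3E)-4-methylhex-3-en-5-yn-1-yl]furan | C#C/C(C)=C/CCc1coc(Cc2ccoc2)c1
F4 | step 12 | chlorobis(cyclopentadienyl)[(1E,3E)-6-[5-(furan-3-ylmethyl)furan-3-yl]-3-methylhexa-1,3-dien-1-yl]zirconium | Cl[Zr](C1C=CC=C1)(C1C=CC=C1)/C=C/C(C)=C/CCc1coc(Cc2ccoc2)c1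
F5 | step 18 | [(4-methoxy-3-methylfuran-2-yl)oxy]trimethylsilane | COc1coc(O[Si](C)(C)C)c1C
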